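## Assumptions
- (S)-(+)-Linalool and (R)-glycidol are purchasable. Note (R)-glycidol becomes the (S)-configured C–O centre once its oxygen is substituted.
- The acetal Claisen gives the E-trisubstituted alkene with high selectivity (chair transition state, R equatorial).
- The allylic carbinol in 16 is destroyed in the Claisen, so it is carried as an epimeric mixture.

## Retrosynthesis
1. Target ← Cα acetate/OH ← ketone 17 (chelation-controlled reduction, then Ac2O, then desilylation).
2. Key step: an acetal (Saucy–Marbet-type) Claisen [3,3] of allylic alcohol 16 with lactone ketal 5 joins the two halves. It forms the CH2–CH2 bond and the E-trisubstituted alkene next to C–OH.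
3. Lactone ring and Cq come from (S)-linalool (oxidative cleavage, lactonisation, Wacker). The carbinol centre comes from (R)-glycidol; the second trisubstituted alkene is made by cross-metathesis with a Kumada-derived furyl butene.
4. Ring order: the γ-lactone is formed first (steps 1–2). The furan is carried in from 3-bromofuran.

## Route

**Step 1**
Reactants: 1, (S)-(+)-linalool
Product: 2, (2S)-2-methyl-2-vinyltetrahydrofuran-5-ol (lactol, anomeric mixture)
Conditions: O3 (1.0 equiv), CH2Cl2, –78 °C; then PPh3, –78 °C → rt
Reagents that add atoms: ozone, [O-][O+]=O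
Why: The electron-rich trisubstituted alkene reacts with ozone far faster than the vinyl group beside the tertiary alcohol. The resulting γ-hydroxy aldehyde closes spontaneously to the lactol, and Cq is untouched.

**Step 2**
Reactants: 2
Product: 3, (S)-5-methyl-5-vinyldihydrofuran-2(3H)-one
Conditions: TEMPO (10 mol %), PhI(OAc)2, CH2Cl2, rt
Reagents that add atoms: none
Why: TEMPO/BAIB oxidation of a lactol gives the lactone, which now masks the tertiary alcohol and the acid.

**Step 3**
Reactants: 3
Product: 4, (S)-5-acetyl-5-methyldihydrofuran-2(3H)-one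
Conditions: PdCl2 (10 mol %), CuCl, O2 (1 atm), DMF/H2O 7:1, 25 → 50 °C
Reagents that add atoms: water, O
Why: Wacker oxidation is Markovnikov for a terminal vinyl group and converts it to the methyl ketone. No new stereocentre forms and Cq is quaternary.

**Step 4**
Reactants: 4
Product: 5, (S)-5-(1,1-dimethoxyethyl)-5-methyldihydrofuran-2(3H)-one
Conditions: HC(OMe)3 (5 equiv), MeOH (2 equiv), cat. TsOH·H2O, CH2Cl2, rt; Et3N quench
Reagents that add atoms: trimethyl orthoformate, COC(OC)OC
Why: Acid-catalysed ketalisation. The ketone has only the methyl side enolisable, so the later enol ether forms regiospecifically.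

**Step 5**
Reactants: 6, 3-bromofuran; 7, 3-butenylmagnesium bromide
Product: 8, 3-(but-3-en-1-yl)furan
Conditions: NiCl2(dppp) (3 mol %), THF, 0 °C → rt
Reagents that add atoms: none beyond the reactants
Why: Kumada sp2–sp3 coupling installs the furyl-ethyl terminus as a terminal alkene, ready for metathesis.

**Step 6**
Reactants: 9, (R)-glycidol; 10, isopropenylmagnesium bromide
Product: 11, (S)-4-methylpent-4-ene-1,2-diol
Conditions: CuI (10 mol %), THF, –30 → 0 °C (2.5 equiv Grignard)
Reagents that add atoms: none beyond the reactants
Why: The Cu-catalysed Grignard attacks the terminal epoxide carbon (SN2). This sets C2 with retention, since the stereocentre is not touched.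

**Step 7**
Reactants: 11
Product: 12, (S)-1,2-bis(TBSO)-4-methylpent-4-ene
Conditions: TBSCl (2.5 equiv), imidazole, DMF, rt
Reagents that add atoms: TBSCl, CC(C)(C)[Si](C)(C)Cl
Why: Silylation of both hydroxyls; the primary one is removed selectively later.

**Step 8**
Reactants: 12; 8 (3 equiv)
Product: 13, (S,E)-1,2-bis(TBSO)-7-(3-furyl)-4-methylhept-4-ene
Conditions: Grubbs II (5 mol %), CH2Cl2, 40 °C
Reagents that add atoms: none beyond the reactants
Why: Cross-metathesis of the 1,1-disubstituted alkene with the excess terminal alkene gives the trisubstituted E-alkene; the stereocentre is remote and unaffected.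

**Step 9**
Reactants: 13
Product: 14, (S,E)-2-TBSO-7-(3-furyl)-4-methylhept-4-en-1-ol
Conditions: HF·pyridine, pyridine, THF, 0 °C → rt
Reagents that add atoms: none
Why: A primary TBS ether is cleaved much faster than the secondary one.

**Step 10**
Reactants: 14
Product: 15, (S,E)-2-TBSO-7-(3-furyl)-4-methylhept-4-enal
Conditions: Dess–Martin periodinane, NaHCO3, CH2Cl2, 0 °C → rt; use crude
Reagents that add atoms: none
Why: Mild, buffered oxidation avoids epimerising the α-silyloxy aldehyde.

**Step 11**
Reactants: 15; 10, isopropenylmagnesium bromide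
Product: 16, 2,6-dimethyl-3-hydroxy-4-TBSO-hepta-1,6-diene-type allylic alcohol, i.e. CH2=C(Me)–CH(OH)–[C2(S)](OTBS)–CH2–C(Me)=CH–CH2CH2-(3-furyl), epimeric mixture at the carbinol
Conditions: THF, –78 °C
Reagents that add atoms: none beyond the reactants
Why: 1,2-Addition gives the secondary methallylic alcohol needed for the Claisen. The new carbinol centre becomes sp2 in step 12, so its configuration is irrelevant.

**Step 12 (key step)**
Reactants: 16; 5 (3 equiv)
Product: 17, ketone (see list)
Conditions: 2,4-dinitrophenol (5 mol %), xylene, 140 °C, sealed tube, 16 h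
Reagents that add atoms: none
Why: Ketal exchange with the allylic alcohol, loss of MeOH and elimination give the allyl 1-(lactonyl)vinyl ether. A chair [3,3] acetal Claisen rearrangement then forms the C–C bond to the methallyl terminus and the E-trisubstituted alkene, with the ketone at Cα.

**Step 13**
Reactants: 17
Product: 18, Cα alcohol (R), TBS-protected
Conditions: Zn(BH4)2 (2 equiv), Et2O/THF, –20 → 0 °C
Reagents that add atoms: none
Why: Zn2+ chelates the ketone oxygen and the lactone ring oxygen. Hydride then enters from the face bearing CH3 rather than the ring CH2, giving Cα = R relative to Cq = S. The lactone and TBS ether are untouched.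

**Step 14**
Reactants: 18
Product: 19, Cα acetate
Conditions: Ac2O, pyridine, cat. DMAP, CH2Cl2, rt
Reagents that add atoms: acetic anhydride, CC(=O)OC(C)=O
Why: DMAP-catalysed acetylation of the hindered secondary alcohol.

**Step 15**
Reactants: 19
Product: 20, 15-acetylirciformonin B
Conditions: HF·pyridine, pyridine, THF, rt
Reagents that add atoms: none
Why: Buffered fluoride removes the TBS ether without touching the acetate, lactone, furan or alkenes. The carbinol is five carbons from the acetate, so migration is unlikely.

## Checks performed
- Every stereocentre is set once and not scrambled. Cq comes from linalool and is quaternary throughout. C2 comes from glycidol and is never enolisable after step 10 (aldehyde used crude at –78 °C). Cα is set in step 13.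
- Both alkenes are E (CM and Claisen).
- Carbon count: 17 is C22 + TBS; adding Ac (2 C) and removing TBS gives C24, matching the target.
- Compound 20 has the same SMILES as the target.

## Compound list
1 | (S)-(+)-linalool | C=C[C@@](C)(O)CCC=C(C)C | starting material
2 | (2S)-2-methyl-2-vinyltetrahydrofuran-5-ol | C=C[C@]1(C)CCC(O)O1 | intermediate
3 | (S)-5-methyl-5-vinyl-γ-butyrolactone | C=C[C@]1(C)CCC(=O)O1 | intermediate
4 | (S)-5-acetyl-5-methyl-γ-butyrolactone | CC(=O)[C@]1(C)CCC(=O)O1 | intermediate
5 | (S)-5-(1,1-dimethoxyethyl)-5-methyl-γ-butyrolactone | COC(C)(OC)[C@]1(C)CCC(=O)O1 | intermediate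
6 | 3-bromofuran | Brc1ccoc1 | starting material
7 | 3-butenylmagnesium bromide | C=CCC[Mg]Br | starting material
8 | 3-(but-3-en-1-yl)furan | C=CCCc1ccoc1 | intermediate
9 | (R)-glycidol | OC[C@@H]1CO1 | starting material
10 | isopropenylmagnesium bromide | C=C(C)[Mg]Br | starting material
11 | (S)-4-methylpent-4-ene-1,2-diol | OC[C@@H](O)CC(C)=C | intermediate
12 | bis-TBS ether of 11 | CC(C)(C)[Si](C)(C)OC[C@@H](O[Si](C)(C)C(C)(C)C)CC(C)=C | intermediate
13 | CM product | CC(C)(C)[Si](C)(C)OC[C@@H](O[Si](C)(C)C(C)(C)C)C/C(C)=C/CCc1ccoc1 | intermediate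
14 | primary alcohol | OC[C@@H](O[Si](C)(C)C(C)(C)C)C/C(C)=C/CCc1ccoc1 | intermediate
15 | α-silyloxy aldehyde | O=C[C@@H](O[Si](C)(C)C(C)(C)C)C/C(C)=C/CCc1ccoc1 | intermediate
16 | allylic alcohol (carbinol epimers) | C=C(C)C(O)[C@@H](O[Si](C)(C)C(C)(C)C)C/C(C)=C/CCc1ccoc1 | intermediate
17 | Claisen ketone | O=C(CC/C(C)=C/[C@@H](O[Si](C)(C)C(C)(C)C)C/C(C)=C/CCc1ccoc1)[C@]1(C)CCC(=O)O1 | intermediate
18 | Cα alcohol | O[C@H](CC/C(C)=C/[C@@H](O[Si](C)(C)C(C)(C)C)C/C(C)=C/CCc1ccoc1)[C@]1(C)CCC(=O)O1 | intermediate
19 | Cα acetate, TBS ether | CC(=O)O[C@H](CC/C(C)=C/[C@@H](O[Si](C)(C)C(C)(C)C)C/C(C)=C/CCc1ccoc1)[C@]1(C)CCC(=O)O1 | intermediate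
20 | 15-acetylirciformonin B | CC(=O)O[C@H](CC/C(C)=C/[C@@H](O)C/C(C)=C/CCc1ccoc1)[C@]1(C)CCC(=O)O1 | target

## Totals
- Total steps: 15
- Longest linear sequence: 10 (glycidol → 11 → 12 → 13 → 14 → 15 → 16 → 17 → 18 → 19 → 20)

## Three steps most likely to fail
1. **Step 13, diastereoselective reduction.** The chelation model with a weakly donating lactone ring oxygen may give only a modest dr.
   Fallback: reduce with L-selectride (Felkin–Anh, giving the Cα epimer), then Mitsunobu with AcOH (inversion) to install the acetate directly.
2. **Step 12, acetal Claisen.** The ketal of an α-acyloxy ketone is hindered and electron-poor, and E/Z control or yield may be poor.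
   Fallback: Carroll rearrangement. Make the acyl Meldrum's acid from the lactone carboxylic acid (from 3 by ozonolysis and Pinnick oxidation), open it with 16 to give the allyl β-ketoester, then heat to rearrange and decarboxylate.
3. **Step 8, cross-metathesis.** Yield or E:Z (expected roughly 5:1) with the 1,1-disubstituted alkene may be insufficient.
   Fallback: build the alkenyl unit by Negishi carboalumination of 4-(3-furyl)-1-butyne, then open (S)-TBS-glycidyl ether with the alkenyl cuprate to give 14-type material directly (as its 1-OTBS ether).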